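(The earlier runs and the new flask were generated by integration from invented constants.)

In the south-east run the complex with two exchanged grew at 0.00117 M min⁻¹ from 30.0 min to 60.0 min and at 0.00111 M min⁻¹ from there to 80.0 min, nearly the same, although the complex with one exchanged fell to a third of its reading. Late growth in that run therefore reads like an enzyme at saturation, zero order in that pool.

| setting | south-east | south-west | south | eta | zeta |
|---|---|---|---|---|---|
| starting complex | 0.20 M | 0.80 M | 0.40 M | 0.40 M | 0.40 M |
| incoming ligand | 0.80 M | 0.80 M | 1.6 M | 0.800 M | 0.800 M |
| remark | run made earlier | run made earlier | run made earlier |  |  |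
| time |  |  |  | 80 min | 120 min |

| run | time / min | starting complex / % | complex with two exchanged / % | over-reaction product / % | complex with one exchanged / % |
|---|---|---|---|---|---|
| south-east | 5.00 | 49.6 | 17.0 | 1.9 | 31.7 |
| south-east | 15.0 | 16.4 | 37.8 | 2.5 | 44.9 |
| south-east | 30.0 | 6.0 | 52.2 | 2.8 | 42.3 |
| south-east | 40.0 | 2.5 | 56.8 | 1.7 | 37.6 |
| south-east | 60.0 | 0.2 | 69.8 | 3.4 | 25.5 |
| south-east | 80.0 | 1.3 | 80.9 | 5.3 | 14.4 |
| south-west | 6.00 | 54.8 | 12.0 | 0 | 31.8 |
| south-west | 10.0 | 42.9 | 14.7 | 0.9 | 39.4 |
| south-west | 20.0 | 32.7 | 18.5 | 0 | 47.3 |
| south-west | 30.0 | 28.5 | 17.8 | 2.0 | 52.5 |
| south-west | 50.0 | 22.8 | 17.6 | 1.1 | 57.0 |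
| south-west | 80.0 | 21.3 | 18.8 | 2.8 | 56.2 |
| south | 6.00 | 22.9 | 38.9 | 0.5 | 37.1 |
| south | 12.0 | 6.1 | 54.3 | 1.9 | 39.0 |
| south | 25.0 | 1.9 | 63.0 | 2.7 | 35.3 |
| south | 40.0 | 0 | 69.3 | 2.3 | 30.8 |
| south | 80.0 | 0 | 85.1 | 1.1 | 10.4 |

(standard deviation of a reading: 1 percentage point)

- the numbers in the tables scatter by 1 percentage point (one standard deviation)
- a reading or a percentage of complex with one exchanged counts all its forms, free or not

* which of these there is most of at the end, counted by the starting complex in it, eta (complex with two exchanged / starting complex / complex with one exchanged / over-reaction product)
* which of these there is most of at the end, counted by the starting complex in it, zeta (complex with two exchanged / starting complex / complex with one exchanged / over-reaction product)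
* how much there is at the end of the one of these that leads, in percent of the starting complex charged: eta
* how much there is at the end of the one of these that leads, in percent of the starting complex charged: zeta

Each exchange takes one incoming ligand, and the over-reaction product is counted here as one exchange. This balance puts mean c(incoming ligand) in the south-east run's late stretch at 0.469 M. Dividing the late growth by it gives 0.00245 min⁻¹, the creep constant g: late molar growth of two-exchanged complex per molar free ligand, as read from that run. First order in ligand is my assumption.

Eta and zeta are one charge, read at two times. In the first instants the starting complex goes fast: the south-east run, with the same ligand charge, had lost half of it by 5.00 min. In the middle, two-exchanged complex appears as a burst. Extrapolating the creep back to zero gives 0.0700 M in the south-east run, while the south-west plateau reads 0.145 M. The geometric mean, taken because eta's charge lies midway between those two by ratio, is my estimate for eta: 25.1% of the complex charged. Then comes the creep. With twice as much ligand as complex, the balance makes free ligand, once the starting complex is gone, equal to the complex not in the two-exchanged form, so that share decays with the constant g. My reckoning gives two-exchanged complex 38.5% in eta and 44.2% in zeta. Taking off over-reaction product as read at the south-east run's last reading, my reckoning puts one-exchanged complex ahead in both, at 56.2% and 50.5%.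

The forecast differs: complex with two exchanged at 58% in eta and complex with two exchanged at 67% in zeta. Its own words on these flasks are “ligand falls to about 0.2 M and conversion slows to about 0.01 min⁻¹”.

The simulation gives complex with one exchanged at 50.8% in eta, and complex with two exchanged at 50.8% in zeta.

    starting complex + incoming ligand → leaving ligand + complex with one exchanged (k = 0.00310 M⁻¹ s⁻¹)
    complex with one exchanged + incoming ligand → leaving ligand + complex with two exchanged (k = 0.00600 M⁻¹ s⁻¹)
    crystals ⇌ complex with one exchanged, rate k3*(cs3 - [complex with one exchanged]) while solid is left; crystals form when [complex with one exchanged] > cs3 (solubility = 9.60 mM, k = 0.00690 s⁻¹)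
    complex with one exchanged → over-reaction product (k = 2.00 × 10⁻⁴ s⁻¹)

My level of two-exchanged complex in eta lay 6.2 percentage points low, but g, started from eta's result, gives a rise to zeta of 5.2 points against 6.1 points. At zeta's end crystals hold nearly all of the one-exchanged complex, and the dissolved part goes 5.9 times faster into two-exchanged complex than into over-reaction product. In the neighbour like zeta but charged with 0.32 M of incoming ligand, the 1.27% of that charge left at 120 min gives, through g, a rise of two-exchanged complex of 0.099 points per 40.0 min. That flask ends with two-exchanged complex at 11.3%.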